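- The ratio of partner to substrate charged in the flask was 1.10, close to the equimolar ratio of one, so I took that symmetric case as the zero of my scale.

| flask | substrate | partner | protic impurity | catalyst | remark | time |
|---|---|---|---|---|---|---|
| birch | 20 mM | 22 mM (in portions, 2) | 1 mM | 0.15 mM | the very flask that is asked about, followed so far; portions every 5.0 s |  |
| larch | 20 mM | 22 mM (in portions, 2) | 0.67 mM | 0.15 mM | run made earlier; portions every 5.0 s |  |
| flask | 20 mM | 22.0 mM (in portions, 2) | 1.00 mM | 0.15 mM | the portions of partner follow each other after 5.0 s, the first at the start | 2.5 min |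

| run | time / s | substrate / % | uncatalysed product / % | target / % | isomer of the product / % |
|---|---|---|---|---|---|
| birch | 12.0 | 43.6 | 8.4 | 18.5 | 29.1 |
| birch | 25.0 | 35.2 | 12.3 | 15.8 | 36.6 |
| birch | 40.0 | 33.3 | 14.9 | 13.6 | 36.3 |
| birch | 50.0 | 32.0 | 18.9 | 12.3 | 35.9 |
| birch | 60.0 | 32.0 | 22.3 | 13.0 | 36.2 |
| birch | 80.0 | 28.9 | 27.0 | 10.7 | 30.6 |
| larch | 10.0 | 47.7 | 8.9 | 19.1 | 26.8 |
| larch | 15.0 | 40.4 | 9.4 | 16.7 | 31.3 |
| larch | 25.0 | 33.2 | 11.4 | 15.4 | 36.3 |
| larch | 40.0 | 32.0 | 16.4 | 12.5 | 35.1 |
| larch | 60.0 | 31.0 | 22.2 | 11.4 | 34.6 |
| larch | 120 | 24.8 | 34.5 | 10.4 | 27.4 |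

(readings scatter by 1 percentage point)



- the species in which most of what was charged as substrate, at 2.5 min sits (substrate / target / isomer of the product / uncatalysed product)
- the largest share itself, whichever of these holds it, in percent of the substrate charged

- I assumed that each substrate lost to any product costs one partner, and that each protic impurity costs one too. That gave 1.00 mM of partner surplus, meaning partner charged less protic impurity less substrate charged. Once the impurity had reacted, partner left should exceed substrate left by this amount, and its sign named the limiting reagent.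
- I took uncatalysed product as bimolecular in substrate and partner. In the birch run it rose at 0.0571 mM s⁻¹ between 25.0 s and 60.0 s, with substrate near 6.72 mM, so I read a constant of 1.10 L mol⁻¹ s⁻¹.
- I treated target and isomer together as a reversible reservoir. In the birch run the 60.0 s readings put their sum, divided by the product of substrate and partner, at 208 L mol⁻¹.
- Holding the 80.0 s rate of 0.0432 mM s⁻¹ constant gave 8.42 mM of uncatalysed product at 2.5 min.
- That constant rate was the weak link. The balance then put substrate at 5.10 mM, where the rate was 0.0343 mM s⁻¹, lower. Averaging the two rates gave 8.11 mM, or 40.6%, more than the 33.9% of target and isomer together and more than the 25.5% of substrate.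
- The forecast said uncatalysed product at 40%, a little below my figure, on the ground that “substrate and isomer slowly drain while the uncatalysed product keeps growing”.
- The flask gave uncatalysed product at 40.9%, so the forecast held.

    substrate + partner ⇌ target (K = 53.0 L mol⁻¹, k = 5.70 L mol⁻¹ s⁻¹)
    substrate + partner ⇌ isomer of the product (K = 140 L mol⁻¹, k = 3.20 L mol⁻¹ s⁻¹)
    target + catalyst ⇌ isomer of the product + catalyst, rate k3*[catalyst]*[target] forward; the back reaction follows from the equilibrium constant (k = 720 L mol⁻¹ s⁻¹)
    substrate + partner → uncatalysed product (k = 1.10 L mol⁻¹ s⁻¹)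
    partner + protic impurity → quenched reagent (k = 27.0 L mol⁻¹ s⁻¹)

- At 2.50 min the flask held 1.00 mM of quenched reagent, and its partner exceeded its substrate by 1.00 mM, as the surplus said. A neighbouring flask, like this one but charged with 13 mM of partner, had a surplus of −8.00 mM, so partner was its limiting reagent and, once its impurity had reacted, its substrate had a floor of 40.0%. At 2.50 min substrate in that neighbouring flask exceeded partner by 8.00 mM, and substrate held most, at 50.4%.

The runs were computed from invented constants, and the scatter is random.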